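**Retrosynthetic overview**
1. Target ⇐ desilylation ⇐ double aromatic Claisen rearrangement of the 7,4'-bis(prenyl) ether: on ring A and on ring B the 1,1-dimethylallyl group sits ortho to a hydroxyl and para to the second ring oxygen (C6, C5').
2. C3 (R) ⇐ Ir-catalysed asymmetric hydrogenation of the C3=C4 bond of an isoflav-3-ene, placed before any terminal alkene exists.
3. Ring C ⇐ one Pd-catalysed (4+2) annulation that forms C2–C3 and C4–C4a together: a (2-iodophenoxy)methylstannane (ring A, O1–C2 already joined) plus the ring B arylacetylene (C3≡C4).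
4. Enabling feature: C2 is a methylene on O1, and O1 sits on C8a next to C4a, so C2 and C4a can be held on one palladium in a five-membered oxapalladacycle (Pd–C4a–C8a–O1–C2) into which C3≡C4 inserts.
5. Ring order: rings A and B are bought (3-(benzyloxy)phenol, 4-(benzyloxy)-2-hydroxybenzaldehyde); ring C is the only ring made (step 5).

Key step: step 5

Assumption: the single stereocentre is C3 of the chroman and is R; the tBu-PHOX enantiomer that gives 3R in step 6 is fixed by a test run, both enantiomers being available.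

Step 1
Reactants: 1 3-(benzyloxy)phenol
Product: 2 5-(benzyloxy)-2-iodophenol
Conditions: I2, NaHCO3, THF/H2O, 0 °C to rt
Reagents that add atoms: iodine, II
Why: Electrophilic aromatic iodination of the phenoxide should place iodine ortho to the hydroxyl and para to the benzyloxy group (the carbon that becomes C4a), the usual course for 3-alkoxyphenols with I2/NaHCO3, any isomer iodinated para to the hydroxyl being removed by chromatography.

Step 2
Reactants: 2 5-(benzyloxy)-2-iodophenol
Product: 3 {[5-(benzyloxy)-2-iodophenoxy]methyl}tributylstannane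
Conditions: Bu3SnCH2I, K2CO3, DMF, rt
Reagents that add atoms: tributyl(iodomethyl)stannane, CCCC[Sn](CCCC)(CCCC)CI
Why: Williamson ether synthesis (SN2 of the phenoxide at the iodomethyl carbon) installs the future C2 on O1 as a CH2–SnBu3 group and leaves the aryl iodide untouched.

Step 3
Reactants: 4 4-(benzyloxy)-2-hydroxybenzaldehyde
Product: 5 4-(benzyloxy)-2-(triisopropylsilyloxy)benzaldehyde
Conditions: TIPSCl, imidazole, DMF, rt
Reagents that add atoms: chlorotriisopropylsilane, CC(C)[Si](Cl)(C(C)C)C(C)C
Why: Standard silylation of the phenol gives a TIPS ether that should survive the organolithium, palladium, hydrogenation, carbonate and thermal steps ahead and leave with fluoride at the end.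

Step 4
Reactants: 5 4-(benzyloxy)-2-(triisopropylsilyloxy)benzaldehyde
Product: 6 4-(benzyloxy)-1-ethynyl-2-(triisopropylsilyloxy)benzene
Conditions: TMSCHN2, LDA, THF, −78 °C to rt; aq NH4Cl
Reagents that add atoms: (trimethylsilyl)diazomethane, C[Si](C)(C)C=[N+]=[N-]
Why: Colvin rearrangement (addition of lithiated TMS-diazomethane to the aldehyde, Peterson elimination, loss of N2 and 1,2-hydride shift) gives the terminal alkyne without the K2CO3/MeOH of the Ohira–Bestmann variant, which could cleave the aryl silyl ether.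

Step 5
Reactants: 3 {[5-(benzyloxy)-2-iodophenoxy]methyl}tributylstannane; 6 4-(benzyloxy)-1-ethynyl-2-(triisopropylsilyloxy)benzene
Product: 8 7-(benzyloxy)-3-[4-(benzyloxy)-2-(triisopropylsilyloxy)phenyl]-2H-chromene, via oxapalladacycle 7 (not isolated)
Conditions: Pd(PPh3)4 (5 mol %), toluene, 100 °C, slow addition of 3 to 6 (1.5 equiv)
Reagents that add atoms: none
Why: Proposed new method: zerovalent palladium adds oxidatively to the C4a–I bond of 3 and the O–CH2–SnBu3 arm transmetalates intramolecularly (loss of Bu3SnI) to the five-membered oxapalladacycle 7, alkyne 6 then inserts into the Pd–C4a bond with C4a going to the unsubstituted alkyne carbon (new C4–C4a bond) and palladium to the aryl-bearing carbon, and C(sp3)–C(sp2) reductive elimination joins C2 to C3 and returns zerovalent palladium. The closest known reaction types are the Larock-type annulation of alkynes by ortho-functionalised aryl iodides and the stoichiometric chemistry of isolable oxapalladacycles made in this way from (2-halophenoxy)methylstannanes, which take up activated alkynes and eliminate to 2H-chromenes; new here is the catalytic domino with an unactivated terminal arylalkyne. Ring C is closed as a formal (4+2) annulation, by ring expansion of the palladacycle through alkyne insertion and ring contraction to the six-membered pyran in the C2–C3 reductive elimination. No stereocentre is created, C3 stays trigonal and is set in step 6. The step needs regioselective insertion (3-aryl and not 4-aryl chromene), which the size difference between H and the ortho-silyloxyaryl group on the alkyne and the preference for aryl over alkyl migration should secure, and it needs insertion to outrun protonolysis of the Pd–CH2 bond by the alkyne C–H, for which base-free, copper-free conditions and slow addition of 3 to an excess of 6 are chosen.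

Step 6
Reactants: 8 7-(benzyloxy)-3-[4-(benzyloxy)-2-(triisopropylsilyloxy)phenyl]-2H-chromene
Product: 9 (R)-7-(benzyloxy)-3-[4-(benzyloxy)-2-(triisopropylsilyloxy)phenyl]chroman
Conditions: [Ir(cod)(tBu-PHOX)]BArF (1 mol %, ligand enantiomer giving 3R), H2 (50 bar), CH2Cl2, rt
Reagents that add atoms: none
Why: Iridium-catalysed asymmetric hydrogenation of an unfunctionalised trisubstituted aryl alkene, a substrate class (3-aryl-2H-chromenes, cyclic stilbenes) for which chiral Ir P,N catalysts are established; the ligand controls the face of C3=C4 that receives H2 and thereby sets C3 as R, and the step is run before any terminal alkene exists in the molecule.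

Step 7
Reactants: 9 (R)-7-(benzyloxy)-3-[4-(benzyloxy)-2-(triisopropylsilyloxy)phenyl]chroman
Product: 10 (R)-3-[4-hydroxy-2-(triisopropylsilyloxy)phenyl]chroman-7-ol
Conditions: H2 (1 atm), Pd/C, EtOAc/MeOH, rt
Reagents that add atoms: none
Why: Hydrogenolysis of both benzyl ethers over Pd/C frees the 7- and 4'-hydroxyls; the aryl TIPS ether, the non-benzylic O1–C2 bond and the C3 stereocentre (a benzylic C–H without a leaving group) should be unaffected.

Step 8
Reactants: 10 (R)-3-[4-hydroxy-2-(triisopropylsilyloxy)phenyl]chroman-7-ol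
Product: 11 (R)-7-(3-methylbut-2-enyloxy)-3-[4-(3-methylbut-2-enyloxy)-2-(triisopropylsilyloxy)phenyl]chroman
Conditions: prenyl bromide, K2CO3, acetone, reflux
Reagents that add atoms: 1-bromo-3-methylbut-2-ene (prenyl bromide), CC(C)=CCBr
Why: Double Williamson O-alkylation (SN2) of the two free phenols with prenyl bromide, the 2'-oxygen staying blocked as the TIPS ether.

Step 9
Reactants: 11 (R)-7-(3-methylbut-2-enyloxy)-3-[4-(3-methylbut-2-enyloxy)-2-(triisopropylsilyloxy)phenyl]chroman
Product: 12 (R)-3-[4-hydroxy-5-(2-methylbut-3-en-2-yl)-2-(triisopropylsilyloxy)phenyl]-6-(2-methylbut-3-en-2-yl)chroman-7-ol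
Conditions: PhNEt2, 190 °C, sealed tube, argon
Reagents that add atoms: none
Why: Two aromatic Claisen rearrangements ([3,3]-sigmatropic shift followed by tautomerisation) should deliver each prenyl group with allylic inversion as a 1,1-dimethylallyl group to the ortho carbon that is para to the other ring oxygen (C6 and C5') rather than to the crowded carbon between two oxygens (C8 and C3'), the para positions being substituted and C3 not being involved.

Step 10
Reactants: 12 (R)-3-[4-hydroxy-5-(2-methylbut-3-en-2-yl)-2-(triisopropylsilyloxy)phenyl]-6-(2-methylbut-3-en-2-yl)chroman-7-ol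
Product: 13 manuifolin E, (R)-3-[2,4-dihydroxy-5-(2-methylbut-3-en-2-yl)phenyl]-6-(2-methylbut-3-en-2-yl)chroman-7-ol
Conditions: TBAF, AcOH, THF, 0 °C
Reagents that add atoms: none
Why: Fluoride-induced cleavage of the aryl silyl ether under acetic acid buffering releases the 2'-hydroxyl without acid-induced cyclisation of the ortho 1,1-dimethylallyl phenols and without touching the terminal alkenes.

**Compound list**
1 | 3-(benzyloxy)phenol | Oc1cccc(OCc2ccccc2)c1 | starting material
2 | 5-(benzyloxy)-2-iodophenol | Oc1cc(OCc2ccccc2)ccc1I | intermediate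
3 | {[5-(benzyloxy)-2-iodophenoxy]methyl}tributylstannane | CCCC[Sn](CCCC)(CCCC)COc1cc(OCc2ccccc2)ccc1I | intermediate
4 | 4-(benzyloxy)-2-hydroxybenzaldehyde | O=Cc1ccc(OCc2ccccc2)cc1O | starting material
5 | 4-(benzyloxy)-2-(triisopropylsilyloxy)benzaldehyde | O=Cc1ccc(OCc2ccccc2)cc1O[Si](C(C)C)(C(C)C)C(C)C | intermediate
6 | 4-(benzyloxy)-1-ethynyl-2-(triisopropylsilyloxy)benzene | C#Cc1ccc(OCc2ccccc2)cc1O[Si](C(C)C)(C(C)C)C(C)C | intermediate
7 | oxapalladacycle of divalent palladium, (PPh3)2Pd bound to the OCH2 carbon (C2) and to C4a of the 4-(benzyloxy)phenoxy unit, five-membered ring Pd–CH2–O–C(aryl)–C(aryl) | C1Oc2cc(OCc3ccccc3)ccc2[Pd-2]1([P+](c1ccccc1)(c1ccccc1)c1ccccc1)[P+](c1ccccc1)(c1ccccc1)c1ccccc1 | intermediate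
8 | 7-(benzyloxy)-3-[4-(benzyloxy)-2-(triisopropylsilyloxy)phenyl]-2H-chromene | C1=C(c2ccc(OCc3ccccc3)cc2O[Si](C(C)C)(C(C)C)C(C)C)COc2cc(OCc3ccccc3)ccc21 | intermediate
9 | (R)-7-(benzyloxy)-3-[4-(benzyloxy)-2-(triisopropylsilyloxy)phenyl]chroman | c1ccccc1COc1ccc2c(c1)OC[C@@H](c1ccc(OCc3ccccc3)cc1O[Si](C(C)C)(C(C)C)C(C)C)C2 | intermediate
10 | (R)-3-[4-hydroxy-2-(triisopropylsilyloxy)phenyl]chroman-7-ol | Oc1ccc2c(c1)OC[C@@H](c1ccc(O)cc1O[Si](C(C)C)(C(C)C)C(C)C)C2 | intermediate
11 | (R)-7-(3-methylbut-2-enyloxy)-3-[4-(3-methylbut-2-enyloxy)-2-(triisopropylsilyloxy)phenyl]chroman | CC(C)=CCOc1ccc2c(c1)OC[C@@H](c1ccc(OCC=C(C)C)cc1O[Si](C(C)C)(C(C)C)C(C)C)C2 | intermediate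
12 | (R)-3-[4-hydroxy-5-(2-methylbut-3-en-2-yl)-2-(triisopropylsilyloxy)phenyl]-6-(2-methylbut-3-en-2-yl)chroman-7-ol | C=CC(C)(C)c1cc2c(cc1O)OC[C@@H](c1cc(C(C)(C)C=C)c(O)cc1O[Si](C(C)C)(C(C)C)C(C)C)C2 | intermediate
13 | manuifolin E, (R)-3-[2,4-dihydroxy-5-(2-methylbut-3-en-2-yl)phenyl]-6-(2-methylbut-3-en-2-yl)chroman-7-ol | C=CC(C)(C)c1cc2c(cc1O)OC[C@@H](c1cc(C(C)(C)C=C)c(O)cc1O)C2 | target

**Step count**
Total: 10 steps. Longest linear sequence: 8 steps (steps 1, 2, 5, 6, 7, 8, 9, 10; the branch through steps 3 and 4 is equally long).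

**Three steps most likely to fail**

Step 5 (proposed new method). What may go wrong: protonolysis of the Pd–CH2 bond of the palladacycle by the alkyne C–H followed by aryl–alkynyl coupling, oligomerisation of the alkyne, or insertion with the opposite regiochemistry. The fallback uses the established phosphonium route to 3-aryl-2H-chromenes; it sets out from 4 and 6 and comes back at 8. Aldehyde 4 is reduced (NaBH4, MeOH) to 5-(benzyloxy)-2-(hydroxymethyl)phenol F1, which with Ph3P·HBr in MeCN should give [4-(benzyloxy)-2-hydroxybenzyl]triphenylphosphonium bromide F2. Alkyne 6 is hydrated ((Ph3P)AuNTf2 cat., wet dioxane) to 1-[4-(benzyloxy)-2-(triisopropylsilyloxy)phenyl]ethanone F3 and brominated at the methyl group (PhNMe3Br3, THF) to 2-bromo-1-[4-(benzyloxy)-2-(triisopropylsilyloxy)phenyl]ethanone F4. O-Alkylation of F2 with F4 (K2CO3, MeCN) gives {4-(benzyloxy)-2-[2-oxo-2-(4-(benzyloxy)-2-(triisopropylsilyloxy)phenyl)ethoxy]benzyl}triphenylphosphonium bromide F5. NaOMe then forms the ylide, and intramolecular Wittig olefination of the ketone closes ring C (O1–C2 and C3=C4 are made instead) to give 8.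

Step 9. What may go wrong: poor regioselectivity on ring A (migration to C8 between the two oxygens), thermal loss of a prenyl group, or cyclisation of the ortho 1,1-dimethylallyl phenols to dihydrobenzofurans at the temperature needed. The fallback replaces the sigmatropic route by halogenation and cross-coupling; it sets out from 10 and comes back at 13. NBS (2 equiv, MeCN, −20 °C) should brominate ortho to each free hydroxyl and para to the other oxygen to give (R)-6-bromo-3-[5-bromo-4-hydroxy-2-(triisopropylsilyloxy)phenyl]chroman-7-ol F6. TBSCl/imidazole gives (R)-6-bromo-3-[5-bromo-4-(tert-butyldimethylsilyloxy)-2-(triisopropylsilyloxy)phenyl]-7-(tert-butyldimethylsilyloxy)chroman F7. Branched-selective (γ) Suzuki–Miyaura coupling with 3-methylbut-2-enylboronic acid pinacol ester (Pd(OAc)2 with a biaryl dialkylphosphine ligand of the type that steers 3,3-disubstituted allylboronates to the branched product, K3PO4, THF/H2O) should give the tris-silyl ether of the target, (R)-7-(tert-butyldimethylsilyloxy)-3-[4-(tert-butyldimethylsilyloxy)-5-(2-methylbut-3-en-2-yl)-2-(triisopropylsilyloxy)phenyl]-6-(2-methylbut-3-en-2-yl)chroman F8. TBAF/AcOH then removes the three silyl groups to give 13.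

Step 6. What may go wrong: slow hydrogenation or poor facial selectivity because of the bulky ortho-silyloxyaryl group on C3. The fallback replaces asymmetric catalysis by resolution, at the cost of half the material; it sets out from 8 and comes back at 10. H2 over Pd/C (EtOAc/MeOH) reduces C3=C4 and removes both benzyl groups in one operation to give racemic 3-[4-hydroxy-2-(triisopropylsilyloxy)phenyl]chroman-7-ol F9. The enantiomers are separated by preparative chromatography on a chiral stationary phase, and the (R)-enantiomer is 10.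

**Further compounds**
F1 | step 5 | 5-(benzyloxy)-2-(hydroxymethyl)phenol | OCc1ccc(OCc2ccccc2)cc1O
F2 | step 5 | [4-(benzyloxy)-2-hydroxybenzyl]triphenylphosphonium bromide | Oc1cc(OCc2ccccc2)ccc1C[P+](c1ccccc1)(c1ccccc1)c1ccccc1.[Br-]
F3 | step 5 | 1-[4-(benzyloxy)-2-(triisopropylsilyloxy)phenyl]ethanone | CC(=O)c1ccc(OCc2ccccc2)cc1O[Si](C(C)C)(C(C)C)C(C)C
F4 | step 5 | 2-bromo-1-[4-(benzyloxy)-2-(triisopropylsilyloxy)phenyl]ethanone | O=C(CBr)c1ccc(OCc2ccccc2)cc1O[Si](C(C)C)(C(C)C)C(C)C
F5 | step 5 | {4-(benzyloxy)-2-[2-oxo-2-(4-(benzyloxy)-2-(triisopropylsilyloxy)phenyl)ethoxy]benzyl}triphenylphosphonium bromide | O=C(COc1cc(OCc2ccccc2)ccc1C[P+](c1ccccc1)(c1ccccc1)c1ccccc1)c1ccc(OCc2ccccc2)cc1O[Si](C(C)C)(C(C)C)C(C)C.[Br-]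
F6 | step 9 | (R)-6-bromo-3-[5-bromo-4-hydroxy-2-(triisopropylsilyloxy)phenyl]chroman-7-ol | Brc1cc2c(cc1O)OC[C@@H](c1cc(Br)c(O)cc1O[Si](C(C)C)(C(C)C)C(C)C)C2
F7 | step 9 | (R)-6-bromo-3-[5-bromo-4-(tert-butyldimethylsilyloxy)-2-(triisopropylsilyloxy)phenyl]-7-(tert-butyldimethylsilyloxy)chroman | Brc1cc2c(cc1O[Si](C)(C)C(C)(C)C)OC[C@@H](c1cc(Br)c(O[Si](C)(C)C(C)(C)C)cc1O[Si](C(C)C)(C(C)C)C(C)C)C2
F8 | step 9 | (R)-7-(tert-butyldimethylsilyloxy)-3-[4-(tert-butyldimethylsilyloxy)-5-(2-methylbut-3-en-2-yl)-2-(triisopropylsilyloxy)phenyl]-6-(2-methylbut-3-en-2-yl)chroman | C=CC(C)(C)c1cc2c(cc1O[Si](C)(C)C(C)(C)C)OC[C@@H](c1cc(C(C)(C)C=C)c(O[Si](C)(C)C(C)(C)C)cc1O[Si](C(C)C)(C(C)C)C(C)C)C2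
F9 | step 6 | racemic 3-[4-hydroxy-2-(triisopropylsilyloxy)phenyl]chroman-7-ol | Oc1ccc2c(c1)OCC(c1ccc(O)cc1O[Si](C(C)C)(C(C)C)C(C)C)C2
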